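**Plan**
Locants used throughout: ring C1 (carries the side chain) =C2H, C3 (CO2H), C4 (aryl), C5 (CO2H), C6 (CO2H); side chain C7=C8–C9(=O)O–lactate.
Retrosynthesis cuts C7=C8 (olefination with the phosphonoacetate of protected (R)-danshensu), then the ring bonds C4–C5 (intramolecular Michael addition) and C1=C2 (olefination), then C1–C6 (Michael addition to a butenolide).
Enabling feature: C5 and C6 are adjacent ring carbons with cis carboxyls, so both carboxyl carbons can be held in one temporary five-membered lactone acetal ring (from a 5-menthyloxy butenolide). In that ring C5 is the only enolisable carbon and C6 cannot epimerise, while C4 is the benzylic β-carbon of the C3 carboxyl (an arylidene ester) and so the natural acceptor for C5.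
Forward: butenolide acetal → C1–C6 by Michael addition → one pot: C1=C2 by olefination with a 2-formylcinnamate, then C4–C5 closure to a cis-fused cyclohexene lactone → amide to aldehyde → side chain → lactone acetal hydrolysed and oxidised to the two acids → debenzylation.
Stereochemistry: C6 from the menthyloxy acetal (anti addition), C5 from the cis fusion of the temporary lactone, C4 from the convex-face placement of the aryl group in the closure, C3 by protonation cis to aryl; the side-chain centre comes from natural (R)-danshensu.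

Key step: step 6

Remark: 5-hydroxyfuran-2(5H)-one and sodium (R)-danshensu are taken as purchasable; aldehyde 10 is carried as the (E)-isomer, and either arylidene geometry is expected to give the same C4 configuration in step 6.

**Route**

Step 1
Reactants: 1 5-hydroxyfuran-2(5H)-one; 2 (+)-menthol
Product: 3 (5S)-5-[(1S,2R,5S)-menthyloxy]furan-2(5H)-one
Conditions: camphorsulfonic acid (cat.), toluene, reflux with water separator; crystallisation from light petroleum, mother liquor re-equilibrated with acid
Reagents that add atoms: none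
Why: Acid-catalysed acetalisation of the cyclic pseudo-acid with the chiral alcohol; the acetal epimers interconvert under acid and the (5S)-epimer should crystallise selectively (crystallisation-induced diastereomer transformation), fixing the centre that later controls C6.

Step 2
Reactants: 3 menthyloxy butenolide; 4 diethyl {2-[methoxy(methyl)amino]-2-oxoethyl}phosphonate
Product: 5 trans-4-substituted 5-menthyloxy-dihydrofuran-2(3H)-one carrying the phosphonoacetamide carbon (C1) on the lactone β-carbon (C6), both C1 epimers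
Conditions: NaH (0.15 eq), THF, 0 °C to rt; NH4Cl work-up
Reagents that add atoms: none
Why: Michael addition of the phosphonate-stabilised carbanion to the butenolide, anti to the menthyloxy group, should set C6; the new C1 centre is irrelevant because it becomes sp2 in step 6.

Step 3
Reactants: 6 3,4-bis(benzyloxy)benzaldehyde; 7 benzyl acrylate
Product: 8 benzyl 2-{[3,4-bis(benzyloxy)phenyl](hydroxy)methyl}prop-2-enoate (racemic)
Conditions: DABCO (1 eq), minimal MeOH, rt, extended reaction time
Reagents that add atoms: none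
Why: Morita–Baylis–Hillman reaction joins the future C3 to the benzylic carbon C4; the carbinol centre needs no control because it is transposed in step 4.

Step 4
Reactants: 8 Baylis–Hillman alcohol
Product: 9 benzyl (2Z)-3-[3,4-bis(benzyloxy)phenyl]-2-(bromomethyl)prop-2-enoate
Conditions: N-bromosuccinimide, Me2S, CH2Cl2, 0 °C to rt
Reagents that add atoms: N-bromosuccinimide, O=C1CCC(=O)N1Br
Why: Bromination with allylic transposition (SN2' displacement of the alkoxysulfonium by bromide) should give the conjugated (Z)-2-(bromomethyl)cinnamate.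

Step 5
Reactants: 9 allylic bromide
Product: 10 benzyl (2E)-3-[3,4-bis(benzyloxy)phenyl]-2-formylprop-2-enoate
Conditions: N-methylmorpholine N-oxide (3 eq), MeCN, rt
Reagents that add atoms: N-methylmorpholine N-oxide, C[N+]1([O-])CCOCC1
Why: Kornblum-type oxidation (O-alkylation of the amine N-oxide, then elimination) should convert the allylic bromide into the aldehyde without touching the benzyl ethers or the ester.

Step 6
Reactants: 5 phosphonate lactone; 10 2-formylcinnamate
Product: 12 cis-fused 3-menthyloxy-1-oxo-3a,6,7,7a-tetrahydroisobenzofuran with C(O)N(OMe)Me on C1, CO2Bn on C3 (trans to aryl) and the aryl group on C4 (trans to the lactone carbonyl), via diene 11 (not isolated)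
Conditions: LiN(SiMe3)2 (1.05 eq), THF, −78 to 0 °C; then 10, 0 °C to rt; then KN(SiMe3)2 (1.1 eq), −78 to −40 °C; AcOH, −78 °C
Reagents that add atoms: none
Why: Deprotonation at C1 (flanked by phosphonate and amide, far more acidic than the lactone CH2) and Horner–Wadsworth–Emmons olefination of the aldehyde of 10 should give diene 11 with the amide trans to C3, so that C6 and C3 are cis on C1=C2; KN(SiMe3)2 then enolises the only acidic position left, the lactone CH2 (C5), the enolate adds to the benzylic β-carbon C4 of the arylidene ester (intramolecular Michael addition) to form C4–C5, and the resulting ester dienolate is protonated at C3. The closest known reaction type is a tandem olefination/Michael annulation, the ring closure being the second stage of a double Michael (Michael-initiated ring closure) sequence. The cyclohexene ring closes 6-endo-trig through C4–C5 onto the existing γ-lactone, which can only become cis-fused. C5 is thus set cis to C6 by the five-membered lactone tether, C4 by a half-chair transition state that keeps the aryl group on the convex face anti to the lactone carbonyl carbon (the alternative puts it syn-axial to the lactone bridge), and C3 by axial α-protonation of the dienolate, which places the ester trans to aryl (also the thermodynamic arrangement at this epimerisable centre); C6 is carried through unchanged because its carboxyl is masked as the acetal and it has no acidic hydrogen. The step needs site selectivity in the first deprotonation (secured by the two activating groups on C1), (E)-selectivity in the olefination (the conjugating amide trans to the larger β-substituent), facial selectivity at C4 (the cis-fused lactone) and α- over γ-protonation (the amide is the weaker acceptor, so the anion reacts as an ester dienolate at C3 and C1=C2 stays in place).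

Step 7
Reactants: 12 bicyclic amide
Product: 13 the corresponding C1 carbaldehyde (enal)
Conditions: Cp2Zr(H)Cl (1.5–2 eq), THF, rt; silica gel/H2O work-up
Reagents that add atoms: none
Why: Chemoselective reduction of the N-methoxy-N-methyl amide by hydrozirconation of its C=O; the zirconated hemiaminal resists further reduction and releases the aldehyde on work-up, while benzyl ester, lactone acetal and the trisubstituted alkene should be left alone.

Step 8
Reactants: 14 sodium (2R)-3-(3,4-dihydroxyphenyl)-2-hydroxypropanoate (sodium danshensu)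
Product: 15 benzyl (2R)-3-[3,4-bis(benzyloxy)phenyl]-2-hydroxypropanoate
Conditions: BnBr (3.1 eq), K2CO3 (2.2 eq), DMF, rt, under N2
Reagents that add atoms: benzyl bromide, BrCc1ccccc1
Why: Williamson-type O-alkylation; under carbonate base only the two phenols and the carboxylate are benzylated, the secondary alcohol stays free and the (R) centre is untouched.

Step 9
Reactants: 15 protected danshensu; 16 (diethoxyphosphoryl)acetic acid
Product: 17 benzyl (2R)-3-[3,4-bis(benzyloxy)phenyl]-2-{[(diethoxyphosphoryl)acetyl]oxy}propanoate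
Conditions: dicyclohexylcarbodiimide, DMAP (cat.), CH2Cl2, 0 °C to rt
Reagents that add atoms: none
Why: Steglich esterification of the secondary alcohol; no bond to the stereocentre is broken.

Step 10
Reactants: 13 enal; 17 phosphonoacetate
Product: 18 (E)-dienoate carrying the protected danshensu ester on C1, lactone acetal intact
Conditions: LiCl, iPr2NEt, MeCN, rt
Reagents that add atoms: none
Why: Horner–Wadsworth–Emmons olefination under Masamune–Roush conditions should give the (E)-configured C7=C8; the mild base is chosen so that the C3 and lactate centres are not epimerised.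

Step 11
Reactants: 18 lactone acetal
Product: 19 the γ-hydroxy lactone (lactol, both anomers)
Conditions: CF3CO2H/H2O/THF, rt to 40 °C
Reagents that add atoms: water, O
Why: Acid hydrolysis of the mixed lactone acetal releases the auxiliary and the lactol (ring tautomer of the C6 aldehyde/C5 acid); the cis C5/C6 relationship is held by the five-membered ring.

Step 12
Reactants: 19 lactol
Product: 20 cis-C5,C6-dicarboxylic acid with all benzyl groups still in place
Conditions: NaClO2, NaH2PO4, 2-methylbut-2-ene, tBuOH/H2O, 0 °C to rt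
Reagents that add atoms: sodium chlorite NaClO2, [Na+].[O-]Cl=O
Why: Pinnick oxidation of the aldehyde tautomer of the lactol under buffered conditions with a hypochlorite scavenger; alkenes, benzyl ethers and esters should be inert.

Step 13
Reactants: 20 hexabenzyl diacid
Product: 21 target, (1R,2R,3S,4R)-3-(3,4-dihydroxyphenyl)-6-[(E)-3-{[(1R)-1-carboxy-2-(3,4-dihydroxyphenyl)ethyl]oxy}-3-oxoprop-1-en-1-yl]cyclohex-5-ene-1,2,4-tricarboxylic acid
Conditions: BCl3 (excess), pentamethylbenzene, CH2Cl2, −78 to 0 °C; MeOH/H2O work-up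
Reagents that add atoms: none
Why: Lewis-acid debenzylation with a benzyl-cation scavenger cleaves the four aryl benzyl ethers and two benzyl esters without hydrogenation, so both C=C bonds, the dienoate ester link and all stereocentres should survive.

**Compound list**
1 | 5-hydroxyfuran-2(5H)-one | O=C1C=CC(O)O1 | starting material
2 | (+)-menthol, (1S,2R,5S)-2-isopropyl-5-methylcyclohexan-1-ol | O[C@H]1C[C@@H](C)CC[C@@H]1C(C)C | starting material
3 | (5S)-5-[(1S,2R,5S)-menthyloxy]furan-2(5H)-one | O=C1C=C[C@@H](O[C@H]2C[C@@H](C)CC[C@@H]2C(C)C)O1 | intermediate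
4 | diethyl {2-[methoxy(methyl)amino]-2-oxoethyl}phosphonate | CCOP(=O)(OCC)CC(=O)N(C)OC | starting material
5 | Michael adduct: 5-menthyloxy-dihydrofuran-2(3H)-one with the CH[P(O)(OEt)2]C(O)N(OMe)Me group on C4, trans to menthyloxy (both epimers at the phosphonate carbon) | O=C1C[C@H](C(C(=O)N(C)OC)P(=O)(OCC)OCC)[C@@H](O[C@H]2C[C@@H](C)CC[C@@H]2C(C)C)O1 | intermediate
6 | 3,4-bis(benzyloxy)benzaldehyde | O=Cc1ccc(OCc2ccccc2)c(OCc2ccccc2)c1 | starting material
7 | benzyl acrylate | C=CC(=O)OCc1ccccc1 | starting material
8 | benzyl 2-{[3,4-bis(benzyloxy)phenyl](hydroxy)methyl}prop-2-enoate (racemic) | C=C(C(=O)OCc1ccccc1)C(O)c1ccc(OCc2ccccc2)c(OCc2ccccc2)c1 | intermediate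
9 | benzyl (2Z)-3-[3,4-bis(benzyloxy)phenyl]-2-(bromomethyl)prop-2-enoate | BrC/C(C(=O)OCc1ccccc1)=C\c1ccc(OCc2ccccc2)c(OCc2ccccc2)c1 | intermediate
10 | benzyl (2E)-3-[3,4-bis(benzyloxy)phenyl]-2-formylprop-2-enoate | O=C/C(C(=O)OCc1ccccc1)=C\c1ccc(OCc2ccccc2)c(OCc2ccccc2)c1 | intermediate
11 | diene: lactone C6 bonded to C1 of a C1=C2–C3=C4 diene, amide on C1 trans to C3, CO2Bn on C3, aryl on C4 cis to C2 (not isolated) | CON(C)C(=O)/C(=C/C(C(=O)OCc1ccccc1)=C\c1ccc(OCc2ccccc2)c(OCc2ccccc2)c1)[C@H]1CC(=O)O[C@@H]1O[C@H]1C[C@@H](C)CC[C@@H]1C(C)C | intermediate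
12 | cis-fused bicyclic lactone acetal with C(O)N(OMe)Me on C1, CO2Bn on C3, 3,4-bis(benzyloxy)phenyl on C4 | CON(C)C(=O)C1=C[C@@H](C(=O)OCc2ccccc2)[C@H](c2ccc(OCc3ccccc3)c(OCc3ccccc3)c2)[C@H]2C(=O)O[C@H](O[C@H]3C[C@@H](C)CC[C@@H]3C(C)C)[C@@H]12 | intermediate
13 | the same bicycle with CHO on C1 | O=CC1=C[C@@H](C(=O)OCc2ccccc2)[C@H](c2ccc(OCc3ccccc3)c(OCc3ccccc3)c2)[C@H]2C(=O)O[C@H](O[C@H]3C[C@@H](C)CC[C@@H]3C(C)C)[C@@H]12 | intermediate
14 | sodium (2R)-3-(3,4-dihydroxyphenyl)-2-hydroxypropanoate | O[C@H](Cc1ccc(O)c(O)c1)C(=O)[O-].[Na+] | starting material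
15 | benzyl (2R)-3-[3,4-bis(benzyloxy)phenyl]-2-hydroxypropanoate | O[C@H](Cc1ccc(OCc2ccccc2)c(OCc2ccccc2)c1)C(=O)OCc1ccccc1 | intermediate
16 | (diethoxyphosphoryl)acetic acid | OC(=O)CP(=O)(OCC)OCC | starting material
17 | benzyl (2R)-3-[3,4-bis(benzyloxy)phenyl]-2-{[(diethoxyphosphoryl)acetyl]oxy}propanoate | CCOP(=O)(OCC)CC(=O)O[C@H](Cc1ccc(OCc2ccccc2)c(OCc2ccccc2)c1)C(=O)OCc1ccccc1 | intermediate
18 | (E)-dienoate ester of protected danshensu on the bicyclic lactone acetal | O=C(/C=C/C1=C[C@@H](C(=O)OCc2ccccc2)[C@H](c2ccc(OCc3ccccc3)c(OCc3ccccc3)c2)[C@H]2C(=O)O[C@H](O[C@H]3C[C@@H](C)CC[C@@H]3C(C)C)[C@@H]12)O[C@H](Cc1ccc(OCc2ccccc2)c(OCc2ccccc2)c1)C(=O)OCc1ccccc1 | intermediate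
19 | the corresponding lactol (γ-hydroxy lactone, both anomers) | O=C(/C=C/C1=C[C@@H](C(=O)OCc2ccccc2)[C@H](c2ccc(OCc3ccccc3)c(OCc3ccccc3)c2)[C@H]2C(=O)OC(O)[C@@H]12)O[C@H](Cc1ccc(OCc2ccccc2)c(OCc2ccccc2)c1)C(=O)OCc1ccccc1 | intermediate
20 | hexabenzyl-protected target with free C5 and C6 carboxylic acids | O=C(/C=C/C1=C[C@@H](C(=O)OCc2ccccc2)[C@H](c2ccc(OCc3ccccc3)c(OCc3ccccc3)c2)[C@@H](C(=O)O)[C@H]1C(=O)O)O[C@H](Cc1ccc(OCc2ccccc2)c(OCc2ccccc2)c1)C(=O)OCc1ccccc1 | intermediate
21 | CNP0327643.1 | O=C(/C=C/C1=C[C@@H](C(=O)O)[C@H](c2ccc(O)c(O)c2)[C@@H](C(=O)O)[C@H]1C(=O)O)O[C@H](Cc1ccc(O)c(O)c1)C(=O)O | target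

**Summary**
Total steps: 13. Longest linear sequence: 9 (steps 3, 4, 5, 6, 7, 10, 11, 12, 13).

Steps most likely to fail:

1. Step 6. The branched phosphonate may olefinate slowly or with poor (E)-selectivity, conjugate addition to 10 may compete, the dienolate may be protonated at C1 (alkene shift), or the enolate may attack the wrong arylidene face. Fallback, setting out from 3: copper-catalysed conjugate addition of (1,3-dioxolan-2-ylmethyl)magnesium bromide (CuBr·SMe2, Me3SiCl, THF, −78 °C) should give the trans dioxolane adduct F1. Mild aqueous AcOH should unmask the aldehyde F2. Amine-catalysed cross-aldol condensation with 10 (pyrrolidine, PhCO2H, CH2Cl2) should give the (E)-configured dienal F3, the geometry now being set by reversible condensation. HC(OMe)3 with pyridinium tosylate should give the dimethyl acetal F4, which takes no part in anion delocalisation. KN(SiMe3)2 (THF, −78 °C; AcOH) should close the ring by the same lactone-enolate Michael addition, α-protonation of the simple ester dienolate giving the bicyclic acetal F5. Dilute aqueous acid then releases the aldehyde, rejoining the route at 13.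

2. Step 11. Cleavage of the hindered lactone acetal may be slow relative to acid hydrolysis of the benzyl and side-chain esters, and C6 may epimerise through the open aldehyde form. Fallback, setting out from 12 (which has only one ester and no side chain): the same aqueous acid hydrolysis should give the lactol F6. Pinnick oxidation should give the diacid F7. BnBr/K2CO3 in DMF should give the dibenzyl ester F8. Cp2Zr(H)Cl should give the aldehyde F9. Olefination with 17 (LiCl, iPr2NEt) should give the octabenzyl-protected compound F10. BCl3/pentamethylbenzene then removes all benzyl groups, rejoining the route at 21.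

3. Step 3. Addition of the electron-rich aldehyde to the acrylate may be very slow, with acrylate oligomerisation taking over. Fallback, setting out from 6 and 7: tandem Michael–aldol reaction triggered by lithium benzenethiolate PhSLi (THF, −78 °C) should give the β-hydroxy sulfide F11. mCPBA at −78 °C should give the sulfoxide F12. Thermal syn-elimination (toluene, 80 °C) then delivers the allylic alcohol, rejoining the route at 8.

**Further compounds**
F1 | step 6 | trans-4-(1,3-dioxolan-2-ylmethyl)-5-menthyloxy-dihydrofuran-2(3H)-one | O=C1C[C@H](CC2OCCO2)[C@@H](O[C@H]2C[C@@H](C)CC[C@@H]2C(C)C)O1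
F2 | step 6 | trans-5-menthyloxy-4-(2-oxoethyl)dihydrofuran-2(3H)-one | O=C1C[C@H](CC=O)[C@@H](O[C@H]2C[C@@H](C)CC[C@@H]2C(C)C)O1
F3 | step 6 | dienal: analogue of 11 with CHO on C1 | O=C/C(=C/C(C(=O)OCc1ccccc1)=C\c1ccc(OCc2ccccc2)c(OCc2ccccc2)c1)[C@H]1CC(=O)O[C@@H]1O[C@H]1C[C@@H](C)CC[C@@H]1C(C)C
F4 | step 6 | dimethyl acetal of F3 | COC(OC)/C(=C/C(C(=O)OCc1ccccc1)=C\c1ccc(OCc2ccccc2)c(OCc2ccccc2)c1)[C@H]1CC(=O)O[C@@H]1O[C@H]1C[C@@H](C)CC[C@@H]1C(C)C
F5 | step 6 | bicyclic lactone acetal with CH(OMe)2 on C1 | COC(OC)C1=C[C@@H](C(=O)OCc2ccccc2)[C@H](c2ccc(OCc3ccccc3)c(OCc3ccccc3)c2)[C@H]2C(=O)O[C@H](O[C@H]3C[C@@H](C)CC[C@@H]3C(C)C)[C@@H]12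
F6 | step 11 | lactol of the bicyclic amide | CON(C)C(=O)C1=C[C@@H](C(=O)OCc2ccccc2)[C@H](c2ccc(OCc3ccccc3)c(OCc3ccccc3)c2)[C@H]2C(=O)OC(O)[C@@H]12
F7 | step 11 | cis-C5,C6-diacid of the cyclohexene amide | CON(C)C(=O)C1=C[C@@H](C(=O)OCc2ccccc2)[C@H](c2ccc(OCc3ccccc3)c(OCc3ccccc3)c2)[C@@H](C(=O)O)[C@H]1C(=O)O
F8 | step 11 | tribenzyl triester of the cyclohexene amide | CON(C)C(=O)C1=C[C@@H](C(=O)OCc2ccccc2)[C@H](c2ccc(OCc3ccccc3)c(OCc3ccccc3)c2)[C@@H](C(=O)OCc2ccccc2)[C@H]1C(=O)OCc1ccccc1
F9 | step 11 | tribenzyl triester with CHO on C1 | O=CC1=C[C@@H](C(=O)OCc2ccccc2)[C@H](c2ccc(OCc3ccccc3)c(OCc3ccccc3)c2)[C@@H](C(=O)OCc2ccccc2)[C@H]1C(=O)OCc1ccccc1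
F10 | step 11 | octabenzyl-protected target | O=C(/C=C/C1=C[C@@H](C(=O)OCc2ccccc2)[C@H](c2ccc(OCc3ccccc3)c(OCc3ccccc3)c2)[C@@H](C(=O)OCc2ccccc2)[C@H]1C(=O)OCc1ccccc1)O[C@H](Cc1ccc(OCc2ccccc2)c(OCc2ccccc2)c1)C(=O)OCc1ccccc1
F11 | step 3 | benzyl 2-{[3,4-bis(benzyloxy)phenyl](hydroxy)methyl}-3-(phenylsulfanyl)propanoate | OC(c1ccc(OCc2ccccc2)c(OCc2ccccc2)c1)C(CSc1ccccc1)C(=O)OCc1ccccc1
F12 | step 3 | benzyl 2-{[3,4-bis(benzyloxy)phenyl](hydroxy)methyl}-3-(phenylsulfinyl)propanoate | OC(c1ccc(OCc2ccccc2)c(OCc2ccccc2)c1)C(CS(=O)c1ccccc1)C(=O)OCc1ccccc1
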